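**Plan**
- Retrosynthesis: first the three esters and the C7/C9 oxygens are removed, then the cyclobutane bond C10–C11 is cut (two enone α′ carbons). C3–C4 and C5–C11 of the cyclohexenone are then cut together, giving a cycloheptene and a 2-pyrone with CO2 put back. The cycloheptene is opened at C4=C5 (metathesis), C9–C10 (crotylboration) and C6–C7 (tert-(hydroxy)prenylation).
- Enabling feature: ring C1–C2–C3–C4–C5–C11 is a 3-methylcyclohex-2-enone. Its O1, C1, C2, C3 and C3-methyl are the 4-oxygen, C4, C5, C6 and 6-methyl of triacetic acid lactone, and C11 is pyrone C3. C11 is cis to the CH2O arm (C14) on C6, so a carboxyl on pyrone C3 can be tied to O14 as a six-membered lactone. That carboxyl is β to the C1 ketone and leaves later as CO2.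
- Forward order: seven-membered ring, then six-membered ring (key step), then four-membered ring, then C7/C9 oxygens and esters.
- Stereochemistry: C6 from the iridium catalyst; C4/C5 from the tether; C10/C11 forced by the ring fusion; C7 by ligand-reinforced borylation anti to CH2OSi; C9 by hydride delivery from O7 (Evans–Tishchenko), which also installs the acetate.
- Locants: C1 ring C=O, C2=C3(CH3), C4 and C11 cyclobutane CH next to C3 and C1, C5 cyclobutane CH, C6 C(CH3)(C14H2O), C7 (OAc), C8 H2, C9 (O-senecioyl), C10 C(CH3).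

Key step: step 13

Assumption: the (R)-Tol-BINAP iridium catalyst of step 1 is taken to give the (2S,3S) anti diol (with the opposite sense the (S)-ligand is used). The C7 carbinol configuration is immaterial, because this centre becomes trigonal in step 16.

Step 1
Reactants: 1 3,3-diethoxypropan-1-ol; 2 2-methyl-2-vinyloxirane (isoprene monoxide)
Product: 3 (2S,3S)-5,5-diethoxy-2-methyl-2-vinylpentane-1,3-diol
Conditions: cyclometalated π-allyl iridium C,O-benzoate catalyst from [Ir(cod)Cl]2, (R)-Tol-BINAP, 4-cyano-3-nitrobenzoic acid and allyl acetate (5 mol %), K3PO4 (5 mol %), two equivalents of the racemic epoxide, THF, 60 °C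
Reagents that add atoms: none
Why: Iridium-catalysed transfer-hydrogenative carbonyl tert-(hydroxy)prenylation: 1 is dehydrogenated to the aldehyde, 2 is ionised to a π-allyl that adds through its disubstituted terminus in a closed chair transition state, so the ligand sets the quaternary centre C6 and the anti C7 carbinol, and the coupling is redox-neutral, joining one molecule of each partner with no co-product.

Step 2
Reactants: 3
Product: 4 (2S,3S)-1,3-bis(tert-butyldimethylsilyloxy)-5,5-diethoxy-2-methyl-2-vinylpentane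
Conditions: TBSOTf (2.3 equiv), 2,6-lutidine, CH2Cl2, −78 °C
Reagents that add atoms: tert-butyldimethylsilyl triflate, CC(C)(C)[Si](C)(C)OS(=O)(=O)C(F)(F)F
Why: The silyl triflate silylates the primary and the hindered secondary hydroxyl at −78 °C, where the acetal is not yet activated.

Step 3
Reactants: 4
Product: 5 (3S,4S)-3,5-bis(tert-butyldimethylsilyloxy)-4-methyl-4-vinylpentanal
Conditions: PPTS (cat.), acetone/H2O (20:1), 40 °C
Reagents that add atoms: water, O
Why: Acid-catalysed transacetalisation to acetone unmasks the aldehyde, and TBS ethers tolerate PPTS.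

Step 4
Reactants: 5; 6 (E)-crotylboronic acid pinacol ester
Product: 8 (6S,7S)-6,8-bis(tert-butyldimethylsilyloxy)-3,7-dimethyl-7-vinyloct-1-en-4-ol (isomers at C3/C4), via pinacol borate ester 7 (not isolated)
Conditions: toluene, 23 °C; then H2O work-up
Reagents that add atoms: none
Why: Allylboration through a six-membered chair transition state gives the α-methylallyl carbinol (C9–C10 bond); the two new centres are uncontrolled and become trigonal later (C9 ketone, C10 enolate).

Step 5
Reactants: 8
Product: 9 (5S,6S)-6-(tert-butyldimethylsilyloxy)-5-[(tert-butyldimethylsilyloxy)methyl]-2,5-dimethylcyclohept-3-en-1-ol (isomers at C1/C2)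
Conditions: second-generation Hoveyda–Grubbs catalyst (5 mol %), toluene (0.005 M), 80 °C
Reagents that add atoms: none
Why: Ring-closing olefin metathesis of the two terminal vinyl groups closes the cycloheptene (cis C4=C5) with loss of ethene.

Step 6
Reactants: 9
Product: 10 (5S,6S)-6-(tert-butyldimethylsilyloxy)-5-[(tert-butyldimethylsilyloxy)methyl]-2,5-dimethylcyclohept-3-en-1-one (C2 epimers)
Conditions: Dess–Martin periodinane, pyridine, CH2Cl2, 0 °C to rt
Reagents that add atoms: none
Why: Dess–Martin oxidation under buffered, non-enolising conditions gives the β,γ-unsaturated ketone without conjugation.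

Step 7
Reactants: 10
Product: 11 ethylene ketal of 10 (1,4-dioxaspiro[4.6]undec-7-ene with 6-CH3, 9-CH3, 9-CH2OTBS, 10-OTBS)
Conditions: 1,2-bis(trimethylsilyloxy)ethane, TMSOTf (5 mol %), CH2Cl2, −78 to −20 °C
Reagents that add atoms: 1,2-bis(trimethylsilyloxy)ethane, C[Si](C)(C)OCCO[Si](C)(C)C
Why: Aprotic silyl-triflate-catalysed ketalisation at low temperature masks the C9 ketone without moving the alkene, so that it can neither conjugate nor lose silanol to an enone during the thermal key step.

Step 8
Reactants: 11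
Product: 12 primary alcohol (C14–OH free; C7–OTBS, C9 ketal and C4=C5 retained)
Conditions: HF·pyridine, pyridine, THF, 0 °C
Reagents that add atoms: none
Why: Buffered HF·pyridine cleaves the primary TBS ether much faster than the secondary neopentylic one, and the ketal is stable.

Step 9
Reactants: 13 tert-butyl methyl malonate; 14 diketene
Product: 16 tert-butyl 4-hydroxy-6-methyl-2-oxo-2H-pyran-3-carboxylate, via acetoacetylmalonate 15 (not isolated)
Conditions: NaH, THF, 0 °C; 14, 0 °C to rt; then AcOH, toluene, 80 °C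
Reagents that add atoms: none
Why: Sodiomalonate is C-acetoacetylated by diketene and the enol oxygen of 15 lactonises onto the methyl ester (better leaving group than tert-butoxide) to give the 3-carboxylated triacetic acid lactone.

Step 10
Reactants: 16
Product: 17 tert-butyl 4-methoxy-6-methyl-2-oxo-2H-pyran-3-carboxylate
Conditions: Me2SO4, K2CO3, acetone, 56 °C
Reagents that add atoms: dimethyl sulfate, COS(=O)(=O)OC
Why: O-Alkylation of the acidic vinylogous-acid hydroxyl at C4 of the pyrone.

Step 11
Reactants: 17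
Product: 18 4-methoxy-6-methyl-2-oxo-2H-pyran-3-carboxylic acid
Conditions: TFA, CH2Cl2, 0 °C to rt
Reagents that add atoms: none
Why: Acidolysis of the tert-butyl ester (loss of 2-methylpropene) leaves the pyrone lactone untouched.

Step 12
Reactants: 18; 12
Product: 20 pyrone ester of 12 (O14 acylated by the C3 carboxyl of the pyrone), via acid chloride 19 (not isolated)
Conditions: (COCl)2, DMF (cat.), CH2Cl2, 0 °C; then 12, pyridine, DMAP (cat.), 0 °C to rt
Reagents that add atoms: none
Why: Acid chloride formation and DMAP-catalysed acylation of the neopentyl primary alcohol attach the pyrone through its C3 carboxyl.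

Step 13
Reactants: 20
Product: 22 tricyclic 2-methoxycyclohexa-1,3-diene δ-lactone (C11=C1(OMe)–C2=C3(CH3); lactone C11–C(=O)–O–C14; C4–H and C5–H cis), via bridged lactone adduct 21 (not isolated)
Conditions: 1,2-dichlorobenzene (0.01 M), BHT, 200 °C, sealed tube, argon
Reagents that add atoms: none
Why: Thermal intramolecular [4+2] cycloaddition of the pyrone diene (termini pyrone C3 and C6) to the only C=C of the cycloheptene gives bridged lactone 21, which at this temperature loses CO2 by retro-[4+2] to diene 22, so that C3–C4 and C5–C11 are made in one operation (closest known type: intramolecular 2-pyrone Diels–Alder/decarboxylation cascades with unactivated tethered alkenes). The six-membered carbocycle closes by the cycloaddition itself and the δ-lactone closes as the fused six-membered tether ring (ester carbonyl on the diene terminus C11, CH2O arm on C6 next to alkene carbon C5). The new centres C4 and C5 are cis because the addition is suprafacial on the cis-cycloheptene, and both bonds form on the face that carries the CH2O arm because the four-atom tether cannot reach the other face; this is the face the target requires. The bridgehead centres of 21 become trigonal on CO2 loss, so endo/exo selectivity is irrelevant. Regioselectivity (pyrone C3 to C5, pyrone C6 to C4) is secured by the tether (six- against seven-membered lactone) and chemoselectivity by the absence of any other alkene, the C9 ketone being held as a ketal. The ester must reach its s-cis conformer and both diene termini are substituted, hence the high temperature and dilution.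

Step 14
Reactants: 22
Product: 25 cis-fused bicyclic hydroxy dione (3-methylcyclohex-2-en-1-one fused at C4–C5 to a cycloheptanone with C6(CH3)(CH2OH), C7–OH cis to C14, C9=O, C10–CH3 epimers), via keto lactone 23 (not isolated), via keto acid 24 (not isolated)
Conditions: 2 M aq. HCl/THF (1:1), 55 °C
Reagents that add atoms: water, O
Why: Aqueous acid hydrolyses the vinylogous methyl carbonate (C1 ketone, C2=C3 retained), the ketal and the silyl ether; β-keto δ-lactone 23 opens to β-keto acid 24, which decarboxylates, and the ring-fusion centres are not enolisable under these conditions (C4 only through the γ-dienol).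

Step 15
Reactants: 25
Product: 26 C14 tert-butyldiphenylsilyl ether of 25
Conditions: TBDPSCl, imidazole, DMF, 0 °C to rt
Reagents that add atoms: tert-butyldiphenylsilyl chloride, CC(C)(C)[Si](Cl)(c1ccccc1)c1ccccc1
Why: The primary hydroxyl is silylated selectively over the hindered secondary one, and the bulky silyl group later shields its face of the seven-membered ring.

Step 16
Reactants: 26
Product: 28 cis-fused bicyclic bis-enone (cyclohex-2-enone C1/C2=C3 and cyclohept-2-enone C9/C8=C7; C10–H epimers; C14–OTBDPS), via mesylate 27 (not isolated)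
Conditions: MsCl, Et3N, CH2Cl2, 0 °C; then DBU, rt
Reagents that add atoms: none
Why: Mesylation and E1cB elimination of the β-mesyloxy ketone give the cycloheptenone; C8 thereby becomes vinylic, which leaves C10 as the only enolisable position of this ketone.

Step 17
Reactants: 28
Product: 30 tricyclic longipina-2,7-diene-1,9-dione with C14–OTBDPS (cyclobutane C4–C5–C11–C10 closed), via dilithium bis-dienolate 29 (not isolated)
Conditions: LDA (2.3 equiv), THF, −78 °C (inverse addition); then CuCl2 (2.2 equiv) in DMF, −78 to 0 °C, 0.005 M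
Reagents that add atoms: none
Why: Proposed new method: double kinetic α′-deprotonation gives the bis(cross-conjugated) dienolate 29, whose only nucleophilic carbons, C10 and C11, are held close together on the same side of the cis ring fusion; one-electron oxidation by CuCl2 of the more electron-rich tetrasubstituted enolate gives a tertiary α-keto radical at C10 that is captured by the neighbouring enolate carbon C11, and the resulting ketyl is oxidised by the second CuCl2, closing the cyclobutane; C10 and C11 can only be joined in the configuration of the target because C10 is tied to C4 and C11 to C5 of the cis-fused bond; the closest known reaction types are the CuCl2-mediated oxidative coupling of ketone lithium enolates to 1,4-diketones and intramolecular oxidative enolate couplings that close five- and six-membered rings, not yet shown for the four-membered ring of a bicyclo[3.1.1]heptane.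

Step 18
Reactants: 30
Product: 32 7-hydroxy-longipin-2-ene-1,9-dione with C14–OTBDPS (7-OH trans to C14), via C7 boronate 31 (not isolated)
Conditions: CuCl (5 mol %), NaOtBu (10 mol %), Josiphos ligand (6 mol %, antipode matched to the substrate bias), B2pin2 (1.1 equiv), MeOH (2 equiv), THF, rt; then NaBO3·4H2O, THF/H2O, 0 °C
Reagents that add atoms: sodium perborate, [Na+].[O-]OB=O
Why: Copper–boryl conjugate addition goes to the disubstituted cycloheptenone (the cyclohexenone is β,β-disubstituted and hindered); boron adds to C7 on the face opposite the CH2OTBDPS arm of C6, reinforced by the matched ligand, and perborate oxidation proceeds with retention.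

Step 19
Reactants: 32; 33 acetaldehyde
Product: 34 7-acetoxy-9-hydroxy-longipin-2-en-1-one with C14–OTBDPS (7-OAc and 9-OH trans)
Conditions: SmI2 (0.3 equiv), 33 (8 equiv), THF, −10 °C
Reagents that add atoms: none
Why: Evans–Tishchenko reduction: the samarium-bound hemiacetal of the C7 hydroxyl and acetaldehyde delivers hydride intramolecularly to the same face of the C9 carbonyl, giving the 1,3-anti C9 alcohol and the C7 acetate in one step; the enone ketone has no β-hydroxyl and is untouched.

Step 20
Reactants: 34; 35 3-methylbut-2-enoic acid (senecioic acid)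
Product: 37 7-acetoxy-9-senecioyloxy-longipin-2-en-1-one with C14–OTBDPS, via mixed anhydride 36 (not isolated)
Conditions: 35, 2,4,6-trichlorobenzoyl chloride, Et3N, THF, rt; then 34, DMAP, toluene, 50 °C
Reagents that add atoms: none
Why: Yamaguchi esterification acylates the hindered C9 hydroxyl through mixed anhydride 36 without deconjugation of the senecioate.

Step 21
Reactants: 37
Product: 38 7-acetoxy-14-hydroxy-9-senecioyloxy-longipin-2-en-1-one
Conditions: HF·pyridine, pyridine, THF, rt
Reagents that add atoms: none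
Why: Fluoride cleavage of the silyl ether under buffered acidic conditions, which avoids acyl migration from O7 to O14.

Step 22
Reactants: 38; 39 (Z)-2-methylbut-2-enoic acid (angelic acid)
Product: 41 CNP0179010.1 (7-acetoxy-14-angeloyloxy-9-senecioyloxy-longipin-2-en-1-one), via mixed anhydride 40 (not isolated)
Conditions: 39, 2,4,6-trichlorobenzoyl chloride, Et3N, toluene, rt; then 38, 75 °C (no nucleophilic catalyst)
Reagents that add atoms: none
Why: Acylation with the 2,4,6-trichlorobenzoyl mixed anhydride of angelic acid in hot toluene without nucleophilic catalyst, conditions under which the Z acyl group should not isomerise to tiglate (Yamaguchi-type esterification).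

**Compound list** (TBS = tert-butyldimethylsilyl, TBDPS = tert-butyldiphenylsilyl)
1 | 3,3-diethoxypropan-1-ol | OCCC(OCC)OCC | starting material
2 | 2-methyl-2-vinyloxirane (racemic) | CC1(C=C)CO1 | starting material
3 | (2S,3S)-5,5-diethoxy-2-methyl-2-vinylpentane-1,3-diol | OC[C@]([C@@H](O)CC(OCC)OCC)(C)C=C | intermediate
4 | (2S,3S)-1,3-bis(TBS-oxy)-5,5-diethoxy-2-methyl-2-vinylpentane | CC(C)(C)[Si](C)(C)OC[C@]([C@@H](O[Si](C)(C)C(C)(C)C)CC(OCC)OCC)(C)C=C | intermediate
5 | (3S,4S)-3,5-bis(TBS-oxy)-4-methyl-4-vinylpentanal | CC(C)(C)[Si](C)(C)OC[C@]([C@@H](O[Si](C)(C)C(C)(C)C)CC=O)(C)C=C | intermediate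
6 | (E)-crotylboronic acid pinacol ester | C/C=C/CB1OC(C)(C)C(C)(C)O1 | starting material
7 | pinacol borate ester of 8 | CC(C)(C)[Si](C)(C)OC[C@]([C@@H](O[Si](C)(C)C(C)(C)C)CC(OB1OC(C)(C)C(C)(C)O1)C(C)C=C)(C)C=C | intermediate (not isolated)
8 | (6S,7S)-6,8-bis(TBS-oxy)-3,7-dimethyl-7-vinyloct-1-en-4-ol, isomers at C3/C4 | CC(C)(C)[Si](C)(C)OC[C@]([C@@H](O[Si](C)(C)C(C)(C)C)CC(O)C(C)C=C)(C)C=C | intermediate
9 | (5S,6S)-6-(TBS-oxy)-5-(TBS-oxymethyl)-2,5-dimethylcyclohept-3-en-1-ol, isomers at C1/C2 | CC(C)(C)[Si](C)(C)OC[C@]1(C)C=CC(C)C(O)C[C@@H]1O[Si](C)(C)C(C)(C)C | intermediate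
10 | (5S,6S)-6-(TBS-oxy)-5-(TBS-oxymethyl)-2,5-dimethylcyclohept-3-en-1-one, C2 epimers | CC(C)(C)[Si](C)(C)OC[C@]1(C)C=CC(C)C(=O)C[C@@H]1O[Si](C)(C)C(C)(C)C | intermediate
11 | ethylene ketal of 10 | CC(C)(C)[Si](C)(C)OC[C@]1(C)C=CC(C)C2(OCCO2)C[C@@H]1O[Si](C)(C)C(C)(C)C | intermediate
12 | primary alcohol from 11 (C14–OH, C7–OTBS, C9 ketal) | OC[C@]1(C)C=CC(C)C2(OCCO2)C[C@@H]1O[Si](C)(C)C(C)(C)C | intermediate
13 | tert-butyl methyl malonate | COC(=O)CC(=O)OC(C)(C)C | starting material
14 | diketene (4-methyleneoxetan-2-one) | C=C1CC(=O)O1 | starting material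
15 | tert-butyl methyl 2-(3-oxobutanoyl)malonate | COC(=O)C(C(=O)CC(C)=O)C(=O)OC(C)(C)C | intermediate (not isolated)
16 | tert-butyl 4-hydroxy-6-methyl-2-oxo-2H-pyran-3-carboxylate | CC1=CC(O)=C(C(=O)OC(C)(C)C)C(=O)O1 | intermediate
17 | tert-butyl 4-methoxy-6-methyl-2-oxo-2H-pyran-3-carboxylate | COC1=C(C(=O)OC(C)(C)C)C(=O)OC(C)=C1 | intermediate
18 | 4-methoxy-6-methyl-2-oxo-2H-pyran-3-carboxylic acid | COC1=C(C(=O)O)C(=O)OC(C)=C1 | intermediate
19 | 4-methoxy-6-methyl-2-oxo-2H-pyran-3-carbonyl chloride | COC1=C(C(=O)Cl)C(=O)OC(C)=C1 | intermediate (not isolated)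
20 | pyrone-3-carboxylate ester of 12 | COC1=C(C(=O)OC[C@]2(C)C=CC(C)C3(OCCO3)C[C@@H]2O[Si](C)(C)C(C)(C)C)C(=O)OC(C)=C1 | intermediate
21 | bridged bicyclo[2.2.2]octene lactone cycloadduct (endo or exo) | COC1=CC2(C)OC(=O)C13C(=O)OC[C@]4(C)[C@H]3[C@H]2C(C)C5(OCCO5)C[C@@H]4O[Si](C)(C)C(C)(C)C | intermediate (not isolated)
22 | tricyclic 2-methoxycyclohexa-1,3-diene δ-lactone | COC1=C2C(=O)OC[C@]3(C)[C@H]2[C@H](C(C)=C1)C(C)C4(OCCO4)C[C@@H]3O[Si](C)(C)C(C)(C)C | intermediate
23 | β-keto δ-lactone (C1 and C9 ketones, C7–OH) | O=C1C2C(=O)OC[C@]3(C)[C@H]2[C@H](C(C)=C1)C(C)C(=O)C[C@@H]3O | intermediate (not isolated)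
24 | β-keto acid (C11–CO2H, C14–OH) | OC[C@]1(C)[C@@H]2C(C(=O)O)C(=O)C=C(C)[C@@H]2C(C)C(=O)C[C@@H]1O | intermediate (not isolated)
25 | cis-fused bicyclic enone ketone diol | OC[C@]1(C)[C@@H]2CC(=O)C=C(C)[C@@H]2C(C)C(=O)C[C@@H]1O | intermediate
26 | C14 TBDPS ether of 25 | CC(C)(C)[Si](c1ccccc1)(c1ccccc1)OC[C@]1(C)[C@@H]2CC(=O)C=C(C)[C@@H]2C(C)C(=O)C[C@@H]1O | intermediate
27 | C7 mesylate of 26 | CC(C)(C)[Si](c1ccccc1)(c1ccccc1)OC[C@]1(C)[C@@H]2CC(=O)C=C(C)[C@@H]2C(C)C(=O)C[C@@H]1OS(C)(=O)=O | intermediate (not isolated)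
28 | cis-fused bicyclic bis-enone, C14–OTBDPS | CC(C)(C)[Si](c1ccccc1)(c1ccccc1)OC[C@]1(C)[C@@H]2CC(=O)C=C(C)[C@@H]2C(C)C(=O)C=C1 | intermediate
29 | dilithium bis-dienolate of 28 | CC(C)(C)[Si](c1ccccc1)(c1ccccc1)OC[C@]1(C)[C@@H]2C=C(O[Li])C=C(C)[C@@H]2C(C)=C(O[Li])C=C1 | intermediate (not isolated)
30 | longipina-2,7-diene-1,9-dione, C14–OTBDPS | CC(C)(C)[Si](c1ccccc1)(c1ccccc1)OC[C@]1(C)[C@@H]2[C@H]3C(=O)C=C(C)[C@@H]2[C@@]3(C)C(=O)C=C1 | intermediate
31 | C7 pinacol boronate of the 7,8-dihydro dione | CC(C)(C)[Si](c1ccccc1)(c1ccccc1)OC[C@]1(C)[C@@H]2[C@H]3C(=O)C=C(C)[C@@H]2[C@@]3(C)C(=O)C[C@H]1B4OC(C)(C)C(C)(C)O4 | intermediate (not isolated)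
32 | 7-hydroxy-longipin-2-ene-1,9-dione, C14–OTBDPS | CC(C)(C)[Si](c1ccccc1)(c1ccccc1)OC[C@]1(C)[C@@H]2[C@H]3C(=O)C=C(C)[C@@H]2[C@@]3(C)C(=O)C[C@H]1O | intermediate
33 | acetaldehyde | CC=O | starting material
34 | 7-acetoxy-9-hydroxy-longipin-2-en-1-one, C14–OTBDPS | CC(C)(C)[Si](c1ccccc1)(c1ccccc1)OC[C@]1(C)[C@@H]2[C@H]3C(=O)C=C(C)[C@@H]2[C@@]3(C)[C@H](O)C[C@H]1OC(C)=O | intermediate
35 | 3-methylbut-2-enoic acid | CC(C)=CC(=O)O | starting material
36 | 3-methylbut-2-enoic 2,4,6-trichlorobenzoic anhydride | CC(C)=CC(=O)OC(=O)c1c(Cl)cc(Cl)cc1Cl | intermediate (not isolated)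
37 | 7-acetoxy-9-senecioyloxy-longipin-2-en-1-one, C14–OTBDPS | CC(C)(C)[Si](c1ccccc1)(c1ccccc1)OC[C@]1(C)[C@@H]2[C@H]3C(=O)C=C(C)[C@@H]2[C@@]3(C)[C@H](OC(=O)C=C(C)C)C[C@H]1OC(C)=O | intermediate
38 | 7-acetoxy-14-hydroxy-9-senecioyloxy-longipin-2-en-1-one | OC[C@]1(C)[C@@H]2[C@H]3C(=O)C=C(C)[C@@H]2[C@@]3(C)[C@H](OC(=O)C=C(C)C)C[C@H]1OC(C)=O | intermediate
39 | (Z)-2-methylbut-2-enoic acid | C/C=C(/C)C(=O)O | starting material
40 | angelic 2,4,6-trichlorobenzoic anhydride | C/C=C(/C)C(=O)OC(=O)c1c(Cl)cc(Cl)cc1Cl | intermediate (not isolated)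
41 | CNP0179010.1 | C/C=C(/C)C(=O)OC[C@]1(C)[C@@H]2[C@H]3C(=O)C=C(C)[C@@H]2[C@@]3(C)[C@H](OC(=O)C=C(C)C)C[C@H]1OC(C)=O | target

**Totals and risks**

Total steps: 22. Longest linear sequence: 19 steps (1–8, 12–22).

Steps most likely to fail:

1. Step 17 (proposed new method). The four-membered ring may not close: the radical from one dienolate may dimerise with a second molecule or be oxidised further before it is captured by C11. Fallback in known chemistry, from 28 back to 30: LDA (1.05 equiv)/TMSCl at −78 °C would remove the secondary C11–H in preference to the tertiary C10–H and give the kinetic trimethylsilyl dienol ether F1. Rubottom oxidation from the convex face would give the C11 α′-hydroxy enone F2 (hydroxyl trans to the C4–C10 bond), and Ms2O/pyridine its mesylate F3. KOtBu in tBuOH/THF would then form the C10 cycloheptadienolate under equilibrating conditions; it displaces the mesylate with inversion (4-exo-tet intramolecular enolate alkylation, the classical closure of pinane-type cyclobutanes) and gives 30.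

2. Step 13 (key step). The hindered, unactivated alkene may react too slowly because the ester tether must adopt its s-cis conformer, so that pyrone decomposition or [1,5]-hydrogen shifts in the diene product take over at the temperature needed. Fallback, from 12 back to 25, forming the same two bonds photochemically: acylation of 12 with 2,2,6-trimethyl-4H-1,3-dioxin-4-one (xylene, 130 °C) would give the acetoacetate F4, and C-acetylation (MgCl2, pyridine, AcCl) the enolised diacetylacetate F5. Irradiation (Pyrex, MeCN) would start an intramolecular de Mayo reaction: [2+2] addition of the enol C=C to the cycloheptene through the same six-membered lactone tether gives the cyclobutanol F6, which opens by retro-aldol to the diketo lactone F7. Aqueous HCl would hydrolyse, decarboxylate and deprotect F7 to the 1,5-diketone diol F8. Pyrrolidine/AcOH aldol condensation through the enamine of the less hindered acetyl group (the one on the CH2) should close the enone and rejoin the route at 25; the regiochemistry of this ring closure is the weak point of the fallback.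

3. Step 19. Hydride transfer may not take place because the samarium hemiacetal chelate cannot reach the C9 carbonyl next to the quaternary C10, or the acetate may migrate between O7 and O9. Fallback, from 32 back to 37: Evans–Saksena reduction (Me4NBH(OAc)3, MeCN/AcOH, −20 °C) would give the anti 7,9-diol F9 by the same intramolecular delivery. Yamaguchi acylation with 35 is expected to take the C9 hydroxyl first, since the C7 hydroxyl sits next to the CH2OTBDPS-bearing quaternary carbon, giving the 9-senecioate 7-alcohol F10. Ac2O/DMAP would then give 37.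

Further compounds
F1 | step 17 | C1 trimethylsilyl dienol ether of 28 (C11=C1(OTMS)–C2=C3) | CC(C)(C)[Si](c1ccccc1)(c1ccccc1)OC[C@]1(C)[C@@H]2C=C(O[Si](C)(C)C)C=C(C)[C@@H]2C(C)C(=O)C=C1
F2 | step 17 | C11 α′-hydroxy derivative of 28 | CC(C)(C)[Si](c1ccccc1)(c1ccccc1)OC[C@]1(C)[C@@H]2[C@@H](O)C(=O)C=C(C)[C@@H]2C(C)C(=O)C=C1
F3 | step 17 | C11 mesylate of F2 | CC(C)(C)[Si](c1ccccc1)(c1ccccc1)OC[C@]1(C)[C@@H]2[C@@H](OS(C)(=O)=O)C(=O)C=C(C)[C@@H]2C(C)C(=O)C=C1
F4 | step 13 | acetoacetate of 12 | CC(=O)CC(=O)OC[C@]1(C)C=CC(C)C2(OCCO2)C[C@@H]1O[Si](C)(C)C(C)(C)C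
F5 | step 13 | diacetylacetate of 12 | CC(=O)C(C(C)=O)C(=O)OC[C@]1(C)C=CC(C)C2(OCCO2)C[C@@H]1O[Si](C)(C)C(C)(C)C
F6 | step 13 | cyclobutanol photoadduct | CC(=O)C12C(=O)OC[C@]3(C)[C@H]1[C@H](C2(C)O)C(C)C4(OCCO4)C[C@@H]3O[Si](C)(C)C(C)(C)C
F7 | step 13 | diketo δ-lactone after retro-aldol | CC(=O)C1C(=O)OC[C@]2(C)[C@H]1[C@H](C(C)=O)C(C)C3(OCCO3)C[C@@H]2O[Si](C)(C)C(C)(C)C
F8 | step 13 | 1,5-diketone diol | OC[C@]1(C)[C@H](CC(C)=O)[C@H](C(C)=O)C(C)C(=O)C[C@@H]1O
F9 | step 19 | anti 7,9-diol, C14–OTBDPS | CC(C)(C)[Si](c1ccccc1)(c1ccccc1)OC[C@]1(C)[C@@H]2[C@H]3C(=O)C=C(C)[C@@H]2[C@@]3(C)[C@H](O)C[C@H]1O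
F10 | step 19 | 9-senecioate 7-alcohol, C14–OTBDPS | CC(C)(C)[Si](c1ccccc1)(c1ccccc1)OC[C@]1(C)[C@@H]2[C@H]3C(=O)C=C(C)[C@@H]2[C@@]3(C)[C@H](OC(=O)C=C(C)C)C[C@H]1O
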